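## Retrosynthetic overview
1. The target comes from O-demethylation of its ring A methyl ether. The two ring B bromines are installed just before that by phenol-directed bromination (para, then ortho) of 2-(2,4-dibromo-6-methoxyphenoxy)phenol.
2. The ring B phenol comes from dehydrogenation (silyl dienol ether, then DDQ) of a 2-aryloxycyclohex-2-enone, so the diaryl ether oxygen is never introduced by an arylation.
3. The enone comes from intramolecular aldol condensation and decarboxylation of a 1,5-keto aldehyde. That aldehyde is made in the key intermolecular Michael addition of tert-butyl 4-aryloxyacetoacetate to acrolein, which forms the C5–C6 bond of ring B.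
4. The β-keto ester comes from Claisen-type acylation of Meldrum's acid with the aryloxyacetic acid. The acid traces back through a Williamson alkylation to 2,4-dibromo-6-methoxyphenol, and that to guaiacol (ortho- then para-bromination).
5. Ring order: ring A is bought as guaiacol. Ring B is the only ring built; it is closed in step 8 and aromatised in step 10.

Assumption: the target has no stereocentre and no stable stereoaxis, so it is achiral and needs no enantiocontrol. The stereocentres of 12 and 15 are racemic and are erased later.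

## Route

Step 1
Reactants: 1 guaiacol (2-methoxyphenol)
Product: 2 2-bromo-6-methoxyphenol
Conditions: t-BuNH2 (2.0 equiv), Br2 (1.0 equiv), toluene, −30 °C; then 1 in CH2Cl2, −78 °C to rt
Reagents that add atoms: bromine, BrBr
Why: In this amine-mediated ortho-selective electrophilic aromatic bromination, the N-bromo-tert-butylamine formed in the flask is a mild bromine donor that reacts only through the hydrogen-bonded ammonium phenoxide and so delivers bromine to the one free position ortho to OH.

Step 2
Reactants: 2 2-bromo-6-methoxyphenol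
Product: 3 2,4-dibromo-6-methoxyphenol
Conditions: NBS (1.0 equiv), MeCN, 0 °C
Reagents that add atoms: N-bromosuccinimide, O=C1CCC(=O)N1Br
Why: Electrophilic aromatic substitution with NBS in a polar solvent goes para to the free OH, the strongest donor on the ring, and both ortho positions are already occupied.

Step 3
Reactants: 3 2,4-dibromo-6-methoxyphenol; 4 ethyl bromoacetate
Product: 5 ethyl 2-(2,4-dibromo-6-methoxyphenoxy)acetate
Conditions: K2CO3 (1.5 equiv), DMF, rt to 50 °C
Reagents that add atoms: none
Why: In this Williamson ether synthesis (SN2) the flanked phenoxide still attacks the unhindered, carbonyl-activated primary bromide cleanly, which fixes the oxygen that becomes the diaryl ether bridge.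

Step 4
Reactants: 5 ethyl 2-(2,4-dibromo-6-methoxyphenoxy)acetate
Product: 6 2-(2,4-dibromo-6-methoxyphenoxy)acetic acid
Conditions: LiOH·H2O (2 equiv), THF/H2O 3:1, rt; then 1 M HCl
Reagents that add atoms: lithium hydroxide LiOH, [Li+].[OH-]
Why: Saponification (BAc2 ester hydrolysis) of an unhindered ethyl ester leaves the aryl bromides and both ether types untouched.

Step 5
Reactants: 6 2-(2,4-dibromo-6-methoxyphenoxy)acetic acid; 7 Meldrum's acid
Product: 8 5-[2-(2,4-dibromo-6-methoxyphenoxy)-1-hydroxyethylidene]-2,2-dimethyl-1,3-dioxane-4,6-dione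
Conditions: DCC (1.1 equiv), DMAP (1.5 equiv), CH2Cl2, 0 °C to rt; filter, wash with aq. KHSO4
Reagents that add atoms: none
Why: In this intermolecular Claisen-type C-acylation, the carbodiimide/DMAP-activated acid acylates the very acidic methylene carbon of Meldrum's acid to give a stable, fully enolised product.

Step 6
Reactants: 8 acyl Meldrum's acid
Product: 10 tert-butyl 4-(2,4-dibromo-6-methoxyphenoxy)-3-oxobutanoate, via acylketene 9 (not isolated)
Conditions: t-BuOH (5 equiv), toluene, 90 °C
Reagents that add atoms: tert-butanol, CC(C)(C)O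
Why: Thermal cycloreversion of the acyl Meldrum's acid expels acetone and CO2, and the resulting acylketene is trapped by nucleophilic addition of tert-butanol to give the β-keto ester.

Step 7 (key step)
Reactants: 10 tert-butyl 4-(2,4-dibromo-6-methoxyphenoxy)-3-oxobutanoate; 11 acrolein
Product: 12 tert-butyl 2-[(2,4-dibromo-6-methoxyphenoxy)acetyl]-5-oxopentanoate (racemic)
Conditions: Et3N (0.1 equiv), CH2Cl2, −20 to 0 °C, 11 (1.05 equiv) added slowly; used crude
Reagents that add atoms: none
Why: In this intermolecular Michael addition only the doubly activated C-2 of the β-keto ester is deprotonated by the weak amine base and adds 1,4 to acrolein, and the new C-2 stereocentre forms racemic, is configurationally labile and disappears in step 8.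

Step 8
Reactants: 12 tert-butyl 2-[(2,4-dibromo-6-methoxyphenoxy)acetyl]-5-oxopentanoate
Product: 16 2-(2,4-dibromo-6-methoxyphenoxy)cyclohex-2-en-1-one, via keto acid 13 (not isolated), via keto aldehyde 14 (not isolated), via aldol 15 (not isolated)
Conditions: TsOH·H2O (0.3 equiv), toluene, 80 °C
Reagents that add atoms: none
Why: This acid-catalysed cascade of tert-butyl ester cleavage, β-keto acid decarboxylation and intramolecular aldol condensation works because the ArOCH2 carbon is the only enolisable position of the 1,5-keto aldehyde that can close a six-membered ring onto the aldehyde, the blocked ortho positions of ring A exclude benzofuran formation, and the two racemic stereocentres of aldol 15 are erased by dehydration.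

Step 9
Reactants: 16 2-(2,4-dibromo-6-methoxyphenoxy)cyclohex-2-en-1-one
Product: 17 tert-butyl{[6-(2,4-dibromo-6-methoxyphenoxy)cyclohexa-1,5-dien-1-yl]oxy}dimethylsilane
Conditions: TBSOTf (1.2 equiv), Et3N (2 equiv), CH2Cl2, 0 °C; aq. NaHCO3 work-up
Reagents that add atoms: tert-butyldimethylsilyl triflate, CC(C)(C)[Si](C)(C)OS(=O)(=O)C(F)(F)F
Why: Soft enolisation (silyl enol ether formation) O-silylates the enone and lets Et3N remove the α'-proton to give the 2-silyloxy-1,3-diene without any strong base that could metalate the bromoarene.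

Step 10
Reactants: 17 silyloxydiene
Product: 18 tert-butyl[2-(2,4-dibromo-6-methoxyphenoxy)phenoxy]dimethylsilane
Conditions: DDQ (1.1 equiv), toluene, 0 °C to rt
Reagents that add atoms: none
Why: In this dehydrogenative aromatisation DDQ abstracts hydride from the cyclohexa-1,3-diene to give an oxygen-stabilised arenium ion that loses a proton, driven by the gain of aromaticity, while the electron-poor ring A is inert.

Step 11
Reactants: 18 aryl TBS ether
Product: 19 2-(2,4-dibromo-6-methoxyphenoxy)phenol
Conditions: TBAF (1.1 equiv), AcOH (1.1 equiv), THF, 0 °C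
Reagents that add atoms: none
Why: Fluoride-mediated desilylation is driven by the strong Si–F bond and the good phenoxide leaving group, and the acetic acid buffer supplies the proton.

Step 12
Reactants: 19 2-(2,4-dibromo-6-methoxyphenoxy)phenol
Product: 20 4-bromo-2-(2,4-dibromo-6-methoxyphenoxy)phenol
Conditions: NBS (1.0 equiv), MeCN, 0 °C
Reagents that add atoms: N-bromosuccinimide, O=C1CCC(=O)N1Br
Why: Electrophilic aromatic bromination goes para to the free OH of ring B, which carries no halogen and is therefore many orders of magnitude more reactive than the dibrominated anisole-type ring A.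

Step 13
Reactants: 20 4-bromo-2-(2,4-dibromo-6-methoxyphenoxy)phenol
Product: 21 2,4-dibromo-6-(2,4-dibromo-6-methoxyphenoxy)phenol
Conditions: t-BuNH2 (2.2 equiv), Br2 (1.1 equiv), toluene, −30 °C; then 20 in CH2Cl2, −78 °C to rt
Reagents that add atoms: bromine, BrBr
Why: As in step 1, this amine-mediated ortho-selective bromination uses an N-bromoamine that reacts only with a free phenol through its ammonium phenoxide, so bromine enters the single open ortho position of ring B and the ether ring A is not touched.

Step 14
Reactants: 21 2,4-dibromo-6-(2,4-dibromo-6-methoxyphenoxy)phenol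
Product: 22 3,5-dibromo-2-(3,5-dibromo-2-hydroxyphenoxy)phenol (target)
Conditions: BBr3 (3 equiv), CH2Cl2, −78 °C to rt; then H2O
Reagents that add atoms: none
Why: In this Lewis acid-mediated aryl methyl ether cleavage boron coordinates the methoxy oxygen and bromide removes the methyl group by SN2, whereas the diaryl ether has no sp3 carbon to attack and the C–Br bonds are inert.

## Compound list
1 | guaiacol (2-methoxyphenol) | COc1ccccc1O | starting material
2 | 2-bromo-6-methoxyphenol | COc1cccc(Br)c1O | intermediate
3 | 2,4-dibromo-6-methoxyphenol | COc1cc(Br)cc(Br)c1O | intermediate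
4 | ethyl bromoacetate | CCOC(=O)CBr | starting material
5 | ethyl 2-(2,4-dibromo-6-methoxyphenoxy)acetate | CCOC(=O)COc1c(Br)cc(Br)cc1OC | intermediate
6 | 2-(2,4-dibromo-6-methoxyphenoxy)acetic acid | OC(=O)COc1c(Br)cc(Br)cc1OC | intermediate
7 | Meldrum's acid (2,2-dimethyl-1,3-dioxane-4,6-dione) | CC1(C)OC(=O)CC(=O)O1 | starting material
8 | 5-[2-(2,4-dibromo-6-methoxyphenoxy)-1-hydroxyethylidene]-2,2-dimethyl-1,3-dioxane-4,6-dione | CC1(C)OC(=O)C(=C(O)COc2c(Br)cc(Br)cc2OC)C(=O)O1 | intermediate
9 | acylketene, 4-(2,4-dibromo-6-methoxyphenoxy)but-1-ene-1,3-dione (not isolated) | O=C=CC(=O)COc1c(Br)cc(Br)cc1OC | intermediate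
10 | tert-butyl 4-(2,4-dibromo-6-methoxyphenoxy)-3-oxobutanoate | CC(C)(C)OC(=O)CC(=O)COc1c(Br)cc(Br)cc1OC | intermediate
11 | acrolein (prop-2-enal) | C=CC=O | starting material
12 | tert-butyl 2-[(2,4-dibromo-6-methoxyphenoxy)acetyl]-5-oxopentanoate (racemic) | CC(C)(C)OC(=O)C(CCC=O)C(=O)COc1c(Br)cc(Br)cc1OC | intermediate
13 | keto acid, 2-[(2,4-dibromo-6-methoxyphenoxy)acetyl]-5-oxopentanoic acid (racemic, not isolated) | OC(=O)C(CCC=O)C(=O)COc1c(Br)cc(Br)cc1OC | intermediate
14 | keto aldehyde, 6-(2,4-dibromo-6-methoxyphenoxy)-5-oxohexanal (not isolated) | O=CCCCC(=O)COc1c(Br)cc(Br)cc1OC | intermediate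
15 | aldol, 2-(2,4-dibromo-6-methoxyphenoxy)-3-hydroxycyclohexan-1-one (racemic diastereomer mixture, not isolated) | O=C1CCCC(O)C1Oc1c(Br)cc(Br)cc1OC | intermediate
16 | 2-(2,4-dibromo-6-methoxyphenoxy)cyclohex-2-en-1-one | O=C1CCCC=C1Oc1c(Br)cc(Br)cc1OC | intermediate
17 | tert-butyl{[6-(2,4-dibromo-6-methoxyphenoxy)cyclohexa-1,5-dien-1-yl]oxy}dimethylsilane | CC(C)(C)[Si](C)(C)OC1=CCCC=C1Oc1c(Br)cc(Br)cc1OC | intermediate
18 | tert-butyl[2-(2,4-dibromo-6-methoxyphenoxy)phenoxy]dimethylsilane | CC(C)(C)[Si](C)(C)Oc1ccccc1Oc1c(Br)cc(Br)cc1OC | intermediate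
19 | 2-(2,4-dibromo-6-methoxyphenoxy)phenol | Oc1ccccc1Oc1c(Br)cc(Br)cc1OC | intermediate
20 | 4-bromo-2-(2,4-dibromo-6-methoxyphenoxy)phenol | Oc1ccc(Br)cc1Oc1c(Br)cc(Br)cc1OC | intermediate
21 | 2,4-dibromo-6-(2,4-dibromo-6-methoxyphenoxy)phenol | Oc1c(Br)cc(Br)cc1Oc1c(Br)cc(Br)cc1OC | intermediate
22 | 3,5-dibromo-2-(3,5-dibromo-2-hydroxyphenoxy)phenol (achiral) | Oc1cc(Br)cc(Br)c1Oc1cc(Br)cc(Br)c1O | target

## Step count and weak points
Total step count: 14. Longest linear sequence: 14 (1 to 22).

The three steps most likely to fail:

1. **Step 7.** The risks are acrolein polymerisation and a second addition to the still acidic C-2. The fallback replaces conjugate addition by alkylation with a masked aldehyde; it sets out from 10 and comes back at 12. The sodium enolate of 10 (NaH, DMF, 0 °C) is alkylated with 2-(2-bromoethyl)-1,3-dioxolane (cat. NaI, 60 °C). This gives tert-butyl 2-[(2,4-dibromo-6-methoxyphenoxy)acetyl]-4-(1,3-dioxolan-2-yl)butanoate F1. Its acetal is hydrolysed with 1 M HCl in THF at rt, which spares the tert-butyl ester and gives 12.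

2. **Step 8.** The risks are intermolecular aldehyde self-condensation and pyran formation in place of carbocyclisation. The fallback takes the six-membered ring ready-made and attaches it to the phenol; it sets out from 3 and comes back at 16. Cyclohex-2-en-1-one is epoxidised (30% H2O2, cat. NaOH, MeOH, 0 °C) to 7-oxabicyclo[4.1.0]heptan-2-one F2. Compound 3 and F2 are then heated with Cs2CO3 (0.2 equiv) in DMF at 80 °C. The phenoxide opens the epoxy ketone at the α-carbon to give 15 as its trans isomer, and E1cB loss of water gives 16.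

3. **Step 10.** The risks are cycloaddition or adduct formation between DDQ and the electron-rich diene, and premature desilylation. The fallback uses selenoxide elimination in place of hydride abstraction; it sets out from 16 and comes back at 19, bypassing steps 9 to 11.
   - The kinetic α'-enolate of 16 (LiN(SiMe3)2, THF, −78 °C) is quenched with PhSeCl. This gives 2-(2,4-dibromo-6-methoxyphenoxy)-6-(phenylselanyl)cyclohex-2-en-1-one F3.
   - Oxidation with H2O2 and pyridine in CH2Cl2 at 0 °C gives 2-(2,4-dibromo-6-methoxyphenoxy)-6-(phenylseleninyl)cyclohex-2-en-1-one F4.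
   - F4 undergoes syn-elimination below rt to 2-(2,4-dibromo-6-methoxyphenoxy)cyclohexa-2,5-dien-1-one F5, and this dienone tautomerises at once to 19.

## Further compounds
F1 | step 7 | tert-butyl 2-[(2,4-dibromo-6-methoxyphenoxy)acetyl]-4-(1,3-dioxolan-2-yl)butanoate (racemic) | CC(C)(C)OC(=O)C(CCC1OCCO1)C(=O)COc1c(Br)cc(Br)cc1OC
F2 | step 8 | 7-oxabicyclo[4.1.0]heptan-2-one (2,3-epoxycyclohexanone, racemic, cis-fused) | O=C1CCCC2OC12
F3 | step 10 | 2-(2,4-dibromo-6-methoxyphenoxy)-6-(phenylselanyl)cyclohex-2-en-1-one (racemic) | O=C1C([Se]c2ccccc2)CCC=C1Oc1c(Br)cc(Br)cc1OC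
F4 | step 10 | 2-(2,4-dibromo-6-methoxyphenoxy)-6-(phenylseleninyl)cyclohex-2-en-1-one (diastereomer mixture) | O=C1C([Se](=O)c2ccccc2)CCC=C1Oc1c(Br)cc(Br)cc1OC
F5 | step 10 | 2-(2,4-dibromo-6-methoxyphenoxy)cyclohexa-2,5-dien-1-one | O=C1C=CCC=C1Oc1c(Br)cc(Br)cc1OC
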